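## Analysis of the target

Target 21 is the C30 apo-carotenoid (3R,5R,8R)-5,8-epoxy-3-hydroxy-5,8-dihydro-8'-apo-β-caroten-8'-al. Carotenoid locants are used throughout: ring A is C1–C6 (C1 gem-dimethyl, C3 carbinol, C5 oxygenated quaternary carbon), C7 and C8 complete ring B, and the chain runs C9–C15 and C15'–C8' (aldehyde).

- **Ring system.** Cyclohexane ring A is fused along C5–C6 to the 2,5-dihydrofuran ring B (O–C5–C6=C7–C8). C8 carries an all-E heptaenal chain with methyl branches at C9, C13, C13' and C9'.
- **Stereocentres.** C3 and C5 are 1,3-related on ring A, with the hydroxyl and the ring oxygen cis. C8 sits across the ring oxygen from C5, with the polyene trans to the C5 methyl (cis to C4).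
- **Sensitive groups.** The C8–O bond is doubly allylic and vinylogously tied to the polyene. Brønsted acids and strong Lewis acids ionise it reversibly to a polyenyl cation, and reclosure scrambles C8. The polyenal is sensitive to light, oxygen and E/Z isomerisation, and the aldehyde cannot be released by acidic acetal hydrolysis.
- **What is hard.** C8 has no neighbouring stereocentre that could bias a cationic ring closure; its nearest centre, C5, offers only methyl versus ring CH2. C8 therefore has to be set without a cation and never see acid afterwards. The cis C3/C5 relation needs oxygen delivered to the hydroxyl face of a tetrasubstituted alkene, and the chain must be joined convergently under non-acidic conditions.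

## Retrosynthetic reasoning

**C8' oxidation level (21 ⇒ 20 ⇒ 19).** The aldehyde is taken back to allylic alcohol 20 and then to ester 19. An ester end can be carried through a basic olefination and is unveiled by hydride and a neutral allylic oxidation, so no acid touches ring B. The forward oxidation must distinguish the polyenylic primary alcohol from the saturated C3 hydroxyl.

**C11=C12 (19 ⇒ 13 + 17).** Cutting the middle of the chain gives two C15 halves. The ring half 13 is the phosphonate nucleophile, so C8–H is never γ to a carbonyl, and 13 needs no functional-group change after the key step. The forward Horner–Wadsworth–Emmons reaction must give the E alkene without opening ring B.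

**C11'=C12' (17 ⇒ 15 + 16; 15 ⇒ 14).** Aldehyde ester 17 comes from one olefination of the symmetrical dialdehyde 16 with the C5 phosphonate 15, itself one Arbuzov step from bromo ester 14. The cut uses the only place where the 1,6-dimethyl pattern of 16 maps onto the chain (C13/C13').

**O–C8, the key cut (13 ⇒ 12).** Ring B is opened at O–C8 to the α-hydroxyallene 12 (C5–OH, C6=C7=C8). The C8 centre becomes an allene axis and the bicycle becomes a monocycle. The forward gold-catalysed 5-endo cycloisomerisation has to close ring B, create the ring-fusion C6=C7 bond and copy the axis into C8 without any ionisation. This cut is chosen because C8 cannot be controlled through a cation, but it can be controlled through a stereospecific axis-to-centre transfer.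

**C8–H and C6–O (12 ⇒ 10).** The allene is taken back to propargylic epoxide 10. A copper-catalysed anti SN2' hydride reduction translates the C5/C6 centres into the axis and leaves O5 on C5. The forward step must deliver hydride to C8 strictly anti to the leaving oxygen.

**Epoxide oxygen (10 ⇒ 9).** The epoxide is removed to give homoallylic alcohol 9. Because O5 is cis to the C3 hydroxyl in the target, that hydroxyl can direct a vanadium-catalysed epoxidation to its own face. C3 thus controls C5/C6, which control the axis, which controls C8: one relay from a single centre.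

**C6–C7 (9 ⇒ 5 + 8; 8 ⇒ 7 ⇒ 6).** A Sonogashira cut separates enol triflate 5 from enyne phosphonate 8, which is made in two steps from enynol 6 via bromide 7. The C9=C10 geometry and the C11 phosphonate arrive ready-made.

**C3 configuration (5 ⇒ 4 ⇒ 2 ⇒ 1).** Triflate 5 comes from ketone 2 via 4. Benzoate 2 arises from the zeaxanthin ring synthon 1 by a Mitsunobu inversion, which sets the C3 configuration the target needs and protects the oxygen for the enolisation.

## Alternatives that were turned down

**Alternative 1:** The textbook route. Disconnection: O–C8 by ring expansion of a 5,6-epoxide at the last stage. Forward key step: assemble the full epoxy apo-carotenal A1 and treat it with a trace of acid, so the epoxide opens at C6 and O5 recloses on C8. Turned down because the closure passes through a free polyenyl cation that is planar at C8, and the only nearby centre (C5) gives no facial bias. Both C8 epimers would form and interconvert under the same acid, so the single isomer would have to be separated at the C30 stage from a labile polyenal. The cis hydroxyl would play no part in setting C8.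

**Alternative 2:** Disconnection: C8–C9. Forward key step: reduce the C11 bicyclic butenolide A2 to its lactol, ionise it and add an alkenyl metal nucleophile to the oxocarbenium ion. Turned down because C8 is again set at a planar cation with the same lack of facial bias. The lactol can also open to a hydroxy enal, and the vinylogous position C6 competes for the nucleophile. Seven double bonds would then have to be built linearly on the acid-labile bicycle, costing more steps than the convergent C15 + C15 union.

**Alternative 3:** Disconnection: O–C8 by SN2 ring closure. Forward key step: cyclodehydration of the (Z)-ene-diol A3, with C8 set beforehand by an asymmetric carbonyl reduction and inverted in the closure. Turned down because two stereo-elements must be made independently. The Z exocyclic C6=C7 bond lies between two quaternary carbons and is accessible only by olefination of a very hindered ketone. The activated C8 leaving group is doubly allylic and would ionise rather than undergo clean inversion.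

Key step: step 9

Assumption: 1, 6, 14 and 16 are taken as purchasable building blocks (1 is the zeaxanthin ring synthon, 16 the C10 dialdehyde of carotenoid manufacture).

## Route

All operations from step 9 onward are run under argon in dim light, with neutral or basic work-up and Et3N-deactivated silica.

Step 1
Reactants: 1 (4R,6R)-4-hydroxy-2,2,6-trimethylcyclohexan-1-one
Product: 2 (1S,5R)-3,3,5-trimethyl-4-oxocyclohexyl benzoate
Conditions: PPh3, DIAD, PhCO2H (1.5 equiv each), THF, 0 °C to rt
Reagents that add atoms: benzoic acid, OC(=O)c1ccccc1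
Why: Mitsunobu reaction; SN2 displacement of the activated secondary hydroxyl by benzoate inverts the carbinol carbon (future C3) to the configuration of the target and protects it in the same operation. The methyl-bearing α-carbon ceases to be a stereocentre in step 2, so its integrity does not matter.

Step 2
Reactants: 2 (1S,5R)-3,3,5-trimethyl-4-oxocyclohexyl benzoate
Product: 4 (1S)-3,5,5-trimethyl-4-{[(trifluoromethyl)sulfonyl]oxy}cyclohex-3-en-1-yl benzoate, via lithium enolate 3 (not isolated)
Conditions: LiN(iPr)2 (1.1 equiv), THF, −78 °C; then PhNTf2, −78 °C to rt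
Reagents that add atoms: N-phenylbis(trifluoromethanesulfonimide), O=S(=O)(N(c1ccccc1)S(=O)(=O)C(F)(F)F)C(F)(F)F
Why: Enolisation and O-sulfonylation to the enol triflate; the ketone has a single α-hydrogen, so only one regioisomer can form. At −78 °C the benzoate, which has no α-hydrogen, should survive the amide base.

Step 3
Reactants: 4 (1S)-3,5,5-trimethyl-4-{[(trifluoromethyl)sulfonyl]oxy}cyclohex-3-en-1-yl benzoate
Product: 5 (4S)-4-hydroxy-2,6,6-trimethylcyclohex-1-en-1-yl trifluoromethanesulfonate
Conditions: iBu2AlH (2.2 equiv), CH2Cl2, −78 °C; aq. potassium sodium tartrate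
Reagents that add atoms: none
Why: Reductive ester cleavage; hydride removes the benzoate as benzyl alcohol at a temperature at which the enol triflate is inert. This frees the hydroxyl that must direct step 7 and avoids basic alcoholysis that could attack the triflate.

Step 4
Reactants: 6 (2E)-3-methylpent-2-en-4-yn-1-ol
Product: 7 (3E)-5-bromo-3-methylpent-3-en-1-yne
Conditions: PBr3 (0.4 equiv), pyridine (cat.), Et2O, −10 to 0 °C
Reagents that add atoms: phosphorus tribromide, BrP(Br)Br
Why: Standard conversion of a primary allylic alcohol into the bromide via its phosphite ester; the low temperature should keep the E double bond and favour the primary, conjugated bromide over the transposed tertiary one.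

Step 5
Reactants: 7 (3E)-5-bromo-3-methylpent-3-en-1-yne
Product: 8 diethyl [(2E)-3-methylpent-2-en-4-yn-1-yl]phosphonate
Conditions: P(OEt)3 (1.2 equiv), toluene, 90 °C, EtBr distilled off
Reagents that add atoms: triethyl phosphite, CCOP(OCC)OCC
Why: Michaelis–Arbuzov reaction of a reactive allylic bromide; it installs the C11 phosphonate before any sensitive ring chemistry, so nothing has to be changed on the ring half after the key step.

Step 6
Reactants: 5 (4S)-4-hydroxy-2,6,6-trimethylcyclohex-1-en-1-yl trifluoromethanesulfonate; 8 diethyl [(2E)-3-methylpent-2-en-4-yn-1-yl]phosphonate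
Product: 9 diethyl {(2E)-5-[(4S)-4-hydroxy-2,6,6-trimethylcyclohex-1-en-1-yl]-3-methylpent-2-en-4-yn-1-yl}phosphonate
Conditions: Pd(PPh3)4 (5 mol%), CuI (10 mol%), Et3N, DMF, rt, degassed
Reagents that add atoms: none
Why: Sonogashira coupling of an enol triflate with a terminal alkyne forms C6–C7. The free hydroxyl and the phosphonate are spectators, and the amine is too weak a base to deprotonate the allylic phosphonate.

Step 7
Reactants: 9 diethyl {(2E)-5-[(4S)-4-hydroxy-2,6,6-trimethylcyclohex-1-en-1-yl]-3-methylpent-2-en-4-yn-1-yl}phosphonate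
Product: 10 diethyl {(2E)-5-[(1R,4R,6R)-4-hydroxy-2,2,6-trimethyl-7-oxabicyclo[4.1.0]heptan-1-yl]-3-methylpent-2-en-4-yn-1-yl}phosphonate
Conditions: VO(acac)2 (5 mol%), t-BuOOH (1.5 equiv, decane), 4 Å sieves, CH2Cl2, 0 °C to rt
Reagents that add atoms: tert-butyl hydroperoxide, CC(C)(C)OO
Why: Hydroxyl-directed epoxidation of a cyclic homoallylic alcohol; the pentavalent vanadium alkoxide formed at O3 delivers the peroxide oxygen to its own face of C5=C6. This sets C5 (R) and C6 with the epoxide cis to the hydroxyl, as the target requires. The C9=C10 bond has no hydroxyl within reach and should stay untouched.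

Step 8
Reactants: 10 diethyl {(2E)-5-[(1R,4R,6R)-4-hydroxy-2,2,6-trimethyl-7-oxabicyclo[4.1.0]heptan-1-yl]-3-methylpent-2-en-4-yn-1-yl}phosphonate
Product: 12 diethyl {(2E)-5-[(2R,4R)-2,4-dihydroxy-2,6,6-trimethylcyclohexylidene]-3-methylpenta-2,4-dien-1-yl}phosphonate (allene axis S), via bis(silyl) ether 11 (not isolated)
Conditions: CuCl (5 mol%), 1,3-bis(2,6-diisopropylphenyl)imidazolium chloride (5 mol%), NaOtBu (12 mol%), (EtO)2MeSiH (3 equiv), toluene, 0 °C to rt; then 1 M aq. NaOH, THF, 0 °C
Reagents that add atoms: none
Why: Copper hydride-catalysed SN2' reduction of a propargyl oxirane to an α-hydroxyallene; the carbene-ligated monovalent copper hydride delivers hydride to C8 anti to the breaking C6–O bond. The C5/C6 centres are thereby translated into an S-configured axis (with ring A drawn flat, C9 on the side of the two hydroxyls and H-8 on the side of the C5 methyl), while O5 stays on C5. The silane converts both oxygens into silyl ethers, which the basic work-up hydrolyses.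

Step 9
Reactants: 12 diethyl {(2E)-5-[(2R,4R)-2,4-dihydroxy-2,6,6-trimethylcyclohexylidene]-3-methylpenta-2,4-dien-1-yl}phosphonate (allene axis S)
Product: 13 diethyl {(2E)-3-[(2R,6R,7aR)-6-hydroxy-4,4,7a-trimethyl-2,4,5,6,7,7a-hexahydro-1-benzofuran-2-yl]but-2-en-1-yl}phosphonate
Conditions: AuCl3 (2 mol%), THF, 0 °C to rt, dark; Et3N quench, filtration through basic alumina
Reagents that add atoms: none
Why: AuCl3 binds the C7=C8 π-bond of the allene on the side away from O5, the tertiary hydroxyl adds to C8 in the plane of C5–C6–C7 (anti-oxyauration), and protodeauration of the σ-vinylgold species at C7 releases the dihydrofuran; this is the established gold-catalysed cycloisomerisation of α-hydroxyallenes to 2,5-dihydrofurans with axis-to-centre chirality transfer. Ring B closes in a 5-endo mode (O5 attacks the distal allene carbon C8 and C6=C7 stays inside the new ring), which also turns the exocyclic allene into the ring-fusion double bond of the target. C8 is the only new stereocentre and is controlled by the allene axis together with C5: O5 must enter in the plane of the future ring B, so the two substituents on C8 keep their sides, and C9 (on the O5 side in 12) ends up cis to C4 and trans to the C5 methyl, which is 8R. The step needs chemoselectivity for O5 over O3; this is secured geometrically, because O3 could reach only C6, through a boat with syn-axial contacts to a strained oxanorbornane, whereas O5 sits next to the allene. It also needs stereospecificity, meaning no ionisation of the doubly allylic C8–O bond or of a gold-bound pentadienyl cation. At the C15 stage the short C9=C10–CH2P arm stabilises such a cation far less than a full polyene would, THF tempers the Lewis acidity of trivalent gold, and the reaction is stopped with Et3N. A Nazarov-type carbocyclisation of the vinylallene would have to form a bond to the fully substituted C6 between two quaternary carbons and should not compete.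

Step 10
Reactants: 14 ethyl (2E)-4-bromo-2-methylbut-2-enoate
Product: 15 ethyl (2E)-4-(diethoxyphosphoryl)-2-methylbut-2-enoate
Conditions: P(OEt)3 (1.2 equiv), neat, 110 °C, EtBr distilled off
Reagents that add atoms: triethyl phosphite, CCOP(OCC)OCC
Why: Michaelis–Arbuzov reaction of an allylic bromide gives the C5 phosphonate that carries C8' at the ester level.

Step 11
Reactants: 15 ethyl (2E)-4-(diethoxyphosphoryl)-2-methylbut-2-enoate; 16 (2E,4E,6E)-2,7-dimethylocta-2,4,6-trienedial
Product: 17 ethyl (2E,4E,6E,8E,10E)-2,6,11-trimethyl-12-oxododeca-2,4,6,8,10-pentaenoate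
Conditions: 16 (3 equiv), LiCl, DBU, MeCN, 0 °C to rt; excess 16 recovered
Reagents that add atoms: none
Why: Horner–Wadsworth–Emmons reaction of an ester-stabilised vinylogous phosphonate under mild amine/lithium salt conditions forms C11'=C12' with E selectivity. The excess of the symmetrical dialdehyde holds the reaction at the mono-olefination stage.

Step 12
Reactants: 13 diethyl {(2E)-3-[(2R,6R,7aR)-6-hydroxy-4,4,7a-trimethyl-2,4,5,6,7,7a-hexahydro-1-benzofuran-2-yl]but-2-en-1-yl}phosphonate; 17 ethyl (2E,4E,6E,8E,10E)-2,6,11-trimethyl-12-oxododeca-2,4,6,8,10-pentaenoate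
Product: 19 ethyl (2E,4E,6E,8E,10E,12E,14E)-15-[(2R,6R,7aR)-6-hydroxy-4,4,7a-trimethyl-2,4,5,6,7,7a-hexahydro-1-benzofuran-2-yl]-2,6,11-trimethylhexadeca-2,4,6,8,10,12,14-heptaenoate, via disodium phosphonate carbanion 18 (not isolated)
Conditions: NaN(SiMe3)2 (2.1 equiv), THF, −78 °C; then 17, −78 to 0 °C; aq. NaHCO3
Reagents that add atoms: none
Why: Horner–Wadsworth–Emmons olefination with an allylic phosphonate forms C11=C12 with E selectivity and reacts only at the aldehyde of 17. The second equivalent of base covers the C3 hydroxyl. The ring ether is a poor leaving group, in the same vinylogous position as the acetal oxygens of the C5 ylides that are standard in polyene synthesis, so ring B should survive the carbanion at low temperature.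

Step 13
Reactants: 19 ethyl (2E,4E,6E,8E,10E,12E,14E)-15-[(2R,6R,7aR)-6-hydroxy-4,4,7a-trimethyl-2,4,5,6,7,7a-hexahydro-1-benzofuran-2-yl]-2,6,11-trimethylhexadeca-2,4,6,8,10,12,14-heptaenoate
Product: 20 (2R,6R,7aR)-2-[(2E,4E,6E,8E,10E,12E,14E)-16-hydroxy-6,11,15-trimethylhexadeca-2,4,6,8,10,12,14-heptaen-2-yl]-4,4,7a-trimethyl-2,4,5,6,7,7a-hexahydro-1-benzofuran-6-ol
Conditions: iBu2AlH (3.5 equiv), CH2Cl2, −78 °C; aq. potassium sodium tartrate
Reagents that add atoms: none
Why: 1,2-Reduction of the conjugated ester to the allylic alcohol; at −78 °C the aluminium hydride should not open the allylic ether of ring B, and the work-up is non-acidic.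

Step 14
Reactants: 20 (2R,6R,7aR)-2-[(2E,4E,6E,8E,10E,12E,14E)-16-hydroxy-6,11,15-trimethylhexadeca-2,4,6,8,10,12,14-heptaen-2-yl]-4,4,7a-trimethyl-2,4,5,6,7,7a-hexahydro-1-benzofuran-6-ol
Product: 21 (2E,4E,6E,8E,10E,12E,14E)-15-[(2R,6R,7aR)-6-hydroxy-4,4,7a-trimethyl-2,4,5,6,7,7a-hexahydro-1-benzofuran-2-yl]-2,6,11-trimethylhexadeca-2,4,6,8,10,12,14-heptaenal
Conditions: activated MnO2 (20 equiv), CH2Cl2, rt, dark
Reagents that add atoms: none
Why: Allylic oxidation with MnO2 is selective for the polyenylic primary alcohol over the saturated C3 hydroxyl and is neutral, so C8 and the E geometry are not put at risk.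

## Compound list

1 | (4R,6R)-4-hydroxy-2,2,6-trimethylcyclohexan-1-one | O=C1C(C)(C)C[C@H](O)C[C@H]1C | starting material
2 | (1S,5R)-3,3,5-trimethyl-4-oxocyclohexyl benzoate | O=C1C(C)(C)C[C@@H](OC(=O)c2ccccc2)C[C@H]1C | intermediate
3 | lithium (4S)-4-(benzoyloxy)-2,6,6-trimethylcyclohex-1-en-1-olate | CC1=C([O-])C(C)(C)C[C@@H](OC(=O)c2ccccc2)C1.[Li+] | intermediate (not isolated)
4 | (1S)-3,5,5-trimethyl-4-{[(trifluoromethyl)sulfonyl]oxy}cyclohex-3-en-1-yl benzoate | CC1=C(OS(=O)(=O)C(F)(F)F)C(C)(C)C[C@@H](OC(=O)c2ccccc2)C1 | intermediate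
5 | (4S)-4-hydroxy-2,6,6-trimethylcyclohex-1-en-1-yl trifluoromethanesulfonate | CC1=C(OS(=O)(=O)C(F)(F)F)C(C)(C)C[C@@H](O)C1 | intermediate
6 | (2E)-3-methylpent-2-en-4-yn-1-ol | C#C/C(C)=C/CO | starting material
7 | (3E)-5-bromo-3-methylpent-3-en-1-yne | C#C/C(C)=C/CBr | intermediate
8 | diethyl [(2E)-3-methylpent-2-en-4-yn-1-yl]phosphonate | C#C/C(C)=C/CP(=O)(OCC)OCC | intermediate
9 | diethyl {(2E)-5-[(4S)-4-hydroxy-2,6,6-trimethylcyclohex-1-en-1-yl]-3-methylpent-2-en-4-yn-1-yl}phosphonate | CC1=C(C#C/C(C)=C/CP(=O)(OCC)OCC)C(C)(C)C[C@@H](O)C1 | intermediate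
10 | diethyl {(2E)-5-[(1R,4R,6R)-4-hydroxy-2,2,6-trimethyl-7-oxabicyclo[4.1.0]heptan-1-yl]-3-methylpent-2-en-4-yn-1-yl}phosphonate (epoxide cis to the hydroxyl) | C[C@@]12C[C@H](O)CC(C)(C)[C@@]1(O2)C#C/C(C)=C/CP(=O)(OCC)OCC | intermediate
11 | bis[diethoxy(methyl)silyl] ether of 12 at O3 and O5, configuration as in 12 | CCO[Si](C)(OCC)O[C@]1(C)C[C@H](O[Si](C)(OCC)OCC)CC(C)(C)C1=[C@]=C([H])/C(C)=C/CP(=O)(OCC)OCC | intermediate (not isolated)
12 | diethyl {(2E)-5-[(2R,4R)-2,4-dihydroxy-2,6,6-trimethylcyclohexylidene]-3-methylpenta-2,4-dien-1-yl}phosphonate, allene axis S (C9 on the side of both hydroxyls, H-8 on the side of the C5 methyl) | C[C@@]1(O)C[C@H](O)CC(C)(C)C1=[C@]=C([H])/C(C)=C/CP(=O)(OCC)OCC | intermediate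
13 | diethyl {(2E)-3-[(2R,6R,7aR)-6-hydroxy-4,4,7a-trimethyl-2,4,5,6,7,7a-hexahydro-1-benzofuran-2-yl]but-2-en-1-yl}phosphonate | CCOP(=O)(OCC)C/C=C(\C)[C@H]1C=C2C(C)(C)C[C@@H](O)C[C@@]2(C)O1 | intermediate
14 | ethyl (2E)-4-bromo-2-methylbut-2-enoate | CCOC(=O)/C(C)=C/CBr | starting material
15 | ethyl (2E)-4-(diethoxyphosphoryl)-2-methylbut-2-enoate | CCOC(=O)/C(C)=C/CP(=O)(OCC)OCC | intermediate
16 | (2E,4E,6E)-2,7-dimethylocta-2,4,6-trienedial | O=C/C(C)=C/C=C/C=C(C)/C=O | starting material
17 | ethyl (2E,4E,6E,8E,10E)-2,6,11-trimethyl-12-oxododeca-2,4,6,8,10-pentaenoate | C\C(C(=O)OCC)=C/C=C/C(C)=C/C=C/C=C(C)/C=O | intermediate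
18 | disodium salt of 13 (O3 alkoxide and C11 carbanion) | CCOP(=O)(OCC)[CH-]/C=C(\C)[C@H]1C=C2C(C)(C)C[C@@H]([O-])C[C@@]2(C)O1.[Na+].[Na+] | intermediate (not isolated)
19 | ethyl (2E,4E,6E,8E,10E,12E,14E)-15-[(2R,6R,7aR)-6-hydroxy-4,4,7a-trimethyl-2,4,5,6,7,7a-hexahydro-1-benzofuran-2-yl]-2,6,11-trimethylhexadeca-2,4,6,8,10,12,14-heptaenoate | C\C(C(=O)OCC)=C/C=C/C(C)=C/C=C/C=C(C)/C=C/C=C(\C)[C@H]1C=C2C(C)(C)C[C@@H](O)C[C@@]2(C)O1 | intermediate
20 | (2R,6R,7aR)-2-[(2E,4E,6E,8E,10E,12E,14E)-16-hydroxy-6,11,15-trimethylhexadeca-2,4,6,8,10,12,14-heptaen-2-yl]-4,4,7a-trimethyl-2,4,5,6,7,7a-hexahydro-1-benzofuran-6-ol | C\C(CO)=C/C=C/C(C)=C/C=C/C=C(C)/C=C/C=C(\C)[C@H]1C=C2C(C)(C)C[C@@H](O)C[C@@]2(C)O1 | intermediate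
21 | (2E,4E,6E,8E,10E,12E,14E)-15-[(2R,6R,7aR)-6-hydroxy-4,4,7a-trimethyl-2,4,5,6,7,7a-hexahydro-1-benzofuran-2-yl]-2,6,11-trimethylhexadeca-2,4,6,8,10,12,14-heptaenal | C\C(C=O)=C/C=C/C(C)=C/C=C/C=C(C)/C=C/C=C(\C)[C@H]1C=C2C(C)(C)C[C@@H](O)C[C@@]2(C)O1 | target

## Step count and risk

Total step count: 14. Longest linear sequence: 10 (steps 1, 2, 3, 6, 7, 8, 9, 12, 13, 14).

**Step 9 (key step).**
- What may go wrong: erosion of the axis-to-centre transfer. The Lewis acid can ionise the doubly allylic C8–O bond of the product, or the gold-bound intermediate can open to a pentadienyl cation; either scrambles C8. Gold may also isomerise the C9=C10 bond.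
- Fallback (sets out from 5 and 8, returns at 13; known chemistry with a different ring-forming event):
  - Hydroboration of the terminal alkyne of 8 with pinacolborane (Cp2ZrHCl cat.) gives diethyl [(2E,4E)-3-methyl-5-(4,4,5,5-tetramethyl-1,3,2-dioxaborolan-2-yl)penta-2,4-dien-1-yl]phosphonate F1.
  - Suzuki–Miyaura coupling of F1 with triflate 5 (PdCl2(dppf), K3PO4, aq. THF) gives diethyl {(2E,4E)-5-[(4S)-4-hydroxy-2,6,6-trimethylcyclohex-1-en-1-yl]-3-methylpenta-2,4-dien-1-yl}phosphonate F2.
  - The hydroxyl-directed epoxidation of step 7 gives diethyl {(2E,4E)-5-[(1S,4R,6R)-4-hydroxy-2,2,6-trimethyl-7-oxabicyclo[4.1.0]heptan-1-yl]-3-methylpenta-2,4-dien-1-yl}phosphonate F3.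
  - A trace of HCl in Et2O at −20 °C effects the classical epoxide-to-furanoid rearrangement. It gives 13 together with its C8 epimer, diethyl {(2E)-3-[(2S,6R,7aR)-6-hydroxy-4,4,7a-trimethyl-2,4,5,6,7,7a-hexahydro-1-benzofuran-2-yl]but-2-en-1-yl}phosphonate F4.
  - The two are separated by chromatography and F4 is returned to the acid for re-equilibration.

**Step 8.**
- What may go wrong: hydride delivery to the wrong face. A copper alkoxide formed at the free O3 or at the epoxide could hand over hydride syn to the leaving oxygen, which would give the allene that leads to the C8 epimer. The copper hydride may also over-reduce the allene or the enyne.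
- Fallback (sets out from 10, returns at 12): palladium-catalysed hydrogenolysis with formate (Pd2(dba)3, PBu3, HCO2NH4, THF, rt). Zerovalent palladium opens the propargylic epoxide by anti oxidative addition to an allenylpalladium species, formate supplies the hydride on palladium, and reductive elimination places hydrogen on C8 anti to the departed oxygen. The stereochemical course thus no longer depends on how a metal hydride approaches the alkyne. This path makes no new compound (F0).

**Step 7.**
- What may go wrong: poor facial selectivity or low conversion. Delivery needs the axial-hydroxyl conformer, which suffers a syn-axial contact with a C1 methyl, and the enyne-conjugated tetrasubstituted alkene is a weak nucleophile.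
- Fallback (sets out from 9, returns at 10): stepwise intramolecular oxygen delivery.
  - Boc2O/DMAP gives the tert-butyl carbonate of 9, diethyl {(2E)-5-[(4S)-4-(tert-butoxycarbonyloxy)-2,6,6-trimethylcyclohex-1-en-1-yl]-3-methylpent-2-en-4-yn-1-yl}phosphonate F5.
  - IBr in toluene at −80 °C closes the carbonate oxygen onto C5 from the face of O3, with iodine anti on C6, giving the 3,5-O-carbonyl-6-iodo compound (cyclic iodocarbonate) F6.
  - K2CO3 in MeOH at 0 °C cleaves the carbonate, and the C5 alkoxide displaces the anti iodide to give 10.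

**Step 12.**
- What may go wrong: ring opening of ring B by vinylogous β-elimination from the allylic carbanion, with loss of C8 integrity on reclosure, and E/Z scrambling of C9=C10 and C11=C12 in the delocalised anion.
- Fallback (sets out from 12, returns at 19): reverse the order of olefination and cyclisation.
  - 12 is deprotonated (NaN(SiMe3)2, 3.1 equiv, THF, −78 °C) and condensed with 17 to give ethyl (2E,4E,6E,8E,10E,12E)-15-[(2R,4R)-2,4-dihydroxy-2,6,6-trimethylcyclohexylidene]-2,6,11,13-tetramethylpentadeca-2,4,6,8,10,12,14-heptaenoate (allene axis S) F7. Its carbanion has no leaving group in the vinylogous position.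
  - F7 is cyclised with AuCl3 as in step 9 to reach 19.

## Further compounds

F1 | step 9 | diethyl [(2E,4E)-3-methyl-5-(4,4,5,5-tetramethyl-1,3,2-dioxaborolan-2-yl)penta-2,4-dien-1-yl]phosphonate | CCOP(=O)(OCC)C/C=C(C)/C=C/B1OC(C)(C)C(C)(C)O1
F2 | step 9 | diethyl {(2E,4E)-5-[(4S)-4-hydroxy-2,6,6-trimethylcyclohex-1-en-1-yl]-3-methylpenta-2,4-dien-1-yl}phosphonate | CC1=C(/C=C/C(C)=C/CP(=O)(OCC)OCC)C(C)(C)C[C@@H](O)C1
F3 | step 9 | diethyl {(2E,4E)-5-[(1S,4R,6R)-4-hydroxy-2,2,6-trimethyl-7-oxabicyclo[4.1.0]heptan-1-yl]-3-methylpenta-2,4-dien-1-yl}phosphonate | C[C@@]12C[C@H](O)CC(C)(C)[C@@]1(O2)/C=C/C(C)=C/CP(=O)(OCC)OCC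
F4 | step 9 | diethyl {(2E)-3-[(2S,6R,7aR)-6-hydroxy-4,4,7a-trimethyl-2,4,5,6,7,7a-hexahydro-1-benzofuran-2-yl]but-2-en-1-yl}phosphonate | CCOP(=O)(OCC)C/C=C(\C)[C@@H]1C=C2C(C)(C)C[C@@H](O)C[C@@]2(C)O1
F0 | step 8 | none | none
F5 | step 7 | diethyl {(2E)-5-[(4S)-4-(tert-butoxycarbonyloxy)-2,6,6-trimethylcyclohex-1-en-1-yl]-3-methylpent-2-en-4-yn-1-yl}phosphonate | CC1=C(C#C/C(C)=C/CP(=O)(OCC)OCC)C(C)(C)C[C@@H](OC(=O)OC(C)(C)C)C1
F6 | step 7 | 3,5-O-carbonyl-6-iodo derivative of the ring of 9 (cyclic carbonate bridging O3 and O5, iodine on C6 anti to O5) | C[C@@]12C[C@@H](CC(C)(C)[C@]1(I)C#C/C(C)=C/CP(=O)(OCC)OCC)OC(=O)O2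
F7 | step 12 | ethyl (2E,4E,6E,8E,10E,12E)-15-[(2R,4R)-2,4-dihydroxy-2,6,6-trimethylcyclohexylidene]-2,6,11,13-tetramethylpentadeca-2,4,6,8,10,12,14-heptaenoate (allene axis S) | C[C@@]1(O)C[C@H](O)CC(C)(C)C1=[C@]=C([H])/C(C)=C/C=C/C(C)=C/C=C/C=C(C)/C=C/C=C(C)/C(=O)OCC
A1 | alternative 1 | (3R,5R,6S)-5,6-epoxy-3-hydroxy-5,6-dihydro-8'-apo-β-caroten-8'-al | C[C@@]12C[C@H](O)CC(C)(C)[C@@]1(O2)/C=C/C(C)=C/C=C/C(C)=C/C=C/C=C(C)/C=C/C=C(C)/C=O
A2 | alternative 2 | (6R,7aR)-6-hydroxy-4,4,7a-trimethyl-5,6,7,7a-tetrahydro-1-benzofuran-2(4H)-one | O=C1C=C2C(C)(C)C[C@@H](O)C[C@@]2(C)O1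
A3 | alternative 3 | diethyl {(2E,4S,5Z)-5-[(2R,4R)-2,4-dihydroxy-2,6,6-trimethylcyclohexylidene]-4-hydroxy-3-methylpent-2-en-1-yl}phosphonate | CCOP(=O)(OCC)C/C=C(\C)[C@@H](O)/C=C1/C(C)(C)C[C@@H](O)C[C@@]1(C)O
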